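A direct plan would build the chain first and the ring last: docosylmagnesium bromide A1 would be acylated with dimethyl oxalate A2 to give methyl 2-oxotetracosanoate A3 as the first intermediate, the enolate of A3 would be nitrovinylated at C3 with (E)-N,N-dimethyl-2-nitroethen-1-amine A4 to give methyl 3-[(E)-2-nitroethenyl]-2-oxotetracosanoate A5 as the cyclisation precursor, and iron in acetic acid would reduce A5 and close the pyrrole ring at N1–C2.
- The nitrovinylation that takes A3 to A5 would be weak: the only skeleton-building step has no close precedent on an enolisable α-keto ester, which self-aldolises and can react at oxygen or twice.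
- The reductive closure at nitrogen that starts from A5 would be weak: a six-electron nitro reduction must run beside a very electrophilic, reducible α-keto ester and passes through an aminovinyl ketone that can polymerise, on the most advanced intermediate.
- The Grignard mono-acylation that joins A1 and A2 to A3 would be weak: the waxy C22 Grignard reagent is prone to Wurtz coupling and poorly soluble at −78 °C, where the stop at the keto ester must be held against double addition.

**Retrosynthetic overview**
- Precursor: docosan-1-ol 1 is oxidised to docosanal 2, which takes up nitromethane 3 (Henry) to nitro alcohol 4; its acetate 5 is a storable mask of a nitroalkene.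
- Key disconnection: the pyrrole (the only ring) is cut at C2–C3 and C4–C5. Methyl isocyanoacetate 6 supplies C5, N1, C2 and the C2 ester; nitroalkene 7, released from 5 in the flask, supplies C3 with its henicosyl chain and C4.
- Feature used: ester at C2, chain at C3 and only hydrogen at C4 and C5 is the pattern a Barton–Zard reaction of a 1-nitroalk-1-ene leaves once nitrite departs from C4. The ring closes at the C4–C5 carbon–carbon bond (via 8 and 9 to target 10), not at nitrogen.
- What the design avoids: no keto ester enolate is functionalised, no reduction at nitrogen is needed (nitrogen arrives as the isocyanide), and no long-chain organometallic is made.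

Key step: step 4

Remark on the chemistry: the target has no stereocentre, so the carbinol centre of 4 and 5 is carried racemic and disappears in step 4.

**Step 1**
Reactants: 1 docosan-1-ol
Product: 2 docosanal
Conditions: TEMPO (0.1 equiv), PhI(OAc)2 (1.1 equiv), CH2Cl2, 30 °C
Reagents that add atoms: none
Why: Oxoammonium (TEMPO/PhI(OAc)2) oxidation of a primary alcohol stops at the aldehyde in the absence of water, and gentle warming keeps the waxy C22 alcohol in solution; no stereocentre is formed.

**Step 2**
Reactants: 2 docosanal; 3 nitromethane
Product: 4 1-nitrotricosan-2-ol (racemic)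
Conditions: MeNO2 (10 equiv), 1,1,3,3-tetramethylguanidine (0.1 equiv), THF, 0 °C to rt; AcOH quench
Reagents that add atoms: nitromethane (3) C[N+](=O)[O-]
Why: Henry (nitroaldol) addition of nitromethane, in large excess to suppress the bis-adduct, to an unhindered aliphatic aldehyde under catalytic guanidine base; the new C2 carbinol centre forms racemic and is erased in step 4.

**Step 3**
Reactants: 4 1-nitrotricosan-2-ol
Product: 5 1-nitrotricosan-2-yl acetate (racemic)
Conditions: Ac2O (1.5 equiv), conc. H2SO4 (cat.), CH2Cl2, 0 °C to rt; aq. NaHCO3
Reagents that add atoms: acetic anhydride CC(=O)OC(C)=O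
Why: Acid-catalysed O-acetylation of the β-nitro alcohol gives the nitroalkene in masked, storable form and avoids the E1cB elimination that amine-promoted acylation would trigger; the racemic centre is untouched.

**Step 4**
Reactants: 5 1-nitrotricosan-2-yl acetate; 6 methyl isocyanoacetate
Product: 10 methyl 3-henicosyl-1H-pyrrole-2-carboxylate, via (E)-1-nitrotricos-1-ene 7 (not isolated), via Michael adduct 8 (not isolated), via 4-nitro-1-pyrroline 9 (not isolated)
Conditions: 6 (1.2 equiv), DBU (2.3 equiv, added over 1 h), THF, 0 to 35 °C; 1 M HCl
Reagents that add atoms: methyl isocyanoacetate (6) [C-]#[N+]CC(=O)OC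
Why: Barton–Zard pyrrole synthesis on a β-acetoxy nitroalkane: DBU first eliminates acetic acid from 5 (E1cB) to release nitroalkene 7, the DBU-generated anion of 6 adds through its α-carbon to the chain-bearing carbon of 7 (forming C2–C3) to give nitronate 8, and the nitronate carbon attacks the isocyanide carbon (forming C4–C5) in a 5-endo-dig closure that gives 1-pyrroline 9 after proton transfer. Base-induced loss of nitrite from 9 and a 1,5-hydrogen shift should then deliver the aromatic 1H-pyrrole. The closest known reaction type is the condensation of 2-acetoxy-1-nitroalkanes or 1-nitroalk-1-enes with alkyl isocyanoacetates to 3-substituted pyrrole-2-carboxylates. The regiochemistry needed (chain at C3 next to the ester carbon, hydrogen at C4 and C5) is secured by the polarity of the nitroalkene, which accepts the nucleophile only at the carbon remote from the nitro group, and by the departure of that nitro group from C4. The chemoselectivity needed over oligomerisation of the aliphatic nitroalkene and its isomerisation to the allylic nitro compound is secured by releasing 7 gradually, through slow addition of DBU, in the presence of the isocyanoacetate. The three transient sp3 centres of 9 are uncontrolled and all vanish on aromatisation, and the methyl ester is inert to DBU in dry THF.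

**Compound list**
1 | docosan-1-ol | CCCCCCCCCCCCCCCCCCCCCCO | starting material
2 | docosanal | CCCCCCCCCCCCCCCCCCCCCC=O | intermediate
3 | nitromethane | C[N+](=O)[O-] | starting material
4 | 1-nitrotricosan-2-ol (racemic) | CCCCCCCCCCCCCCCCCCCCCC(O)C[N+](=O)[O-] | intermediate
5 | 1-nitrotricosan-2-yl acetate (racemic) | CCCCCCCCCCCCCCCCCCCCCC(OC(C)=O)C[N+](=O)[O-] | intermediate
6 | methyl isocyanoacetate | [C-]#[N+]CC(=O)OC | starting material
7 | (E)-1-nitrotricos-1-ene | CCCCCCCCCCCCCCCCCCCCC/C=C/[N+](=O)[O-] | intermediate
8 | methyl 2-isocyano-3-(nitromethyl)tetracosanoate (formed as its nitronate, diastereomer mixture) | CCCCCCCCCCCCCCCCCCCCCC(C[N+](=O)[O-])C([N+]#[C-])C(=O)OC | intermediate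
9 | methyl 3-henicosyl-4-nitro-3,4-dihydro-2H-pyrrole-2-carboxylate (diastereomer mixture) | CCCCCCCCCCCCCCCCCCCCCC1C(C(=O)OC)N=CC1[N+](=O)[O-] | intermediate
10 | methyl 3-henicosyl-1H-pyrrole-2-carboxylate (achiral) | CCCCCCCCCCCCCCCCCCCCCc1cc[nH]c1C(=O)OC | target

**Count and risk**
Total step count: 4. Longest linear sequence: 4 steps (1 to 2 to 4 to 5 to 10).

Steps most likely to fail:

Step 4 (key step). Base-induced oligomerisation of the unbranched nitroalkene, or its isomerisation to the allylic nitro compound, may outrun the Michael addition; the isocyanoacetate anion may also self-condense. The fallback sets out from docosanal 2. Seyferth–Gilbert homologation with the Ohira–Bestmann reagent (dimethyl (1-diazo-2-oxopropyl)phosphonate, K2CO3, MeOH/THF, rt) would give tricos-1-yne F1. Ag2CO3 (0.1 equiv) in 1,4-dioxane at 80 °C would then join F1 and methyl isocyanoacetate 6 in the known silver-catalysed alkyne–isocyanide cycloaddition, which gives 2,3-disubstituted pyrroles from terminal alkynes. It comes back to the route at target 10 and needs neither a nitro compound nor a base-labile alkene.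

Step 2. The nitroaldol equilibrium may stay on the side of the poorly soluble aldehyde, which then self-condenses, or the product nitronate may add to a second aldehyde. The fallback sets out from docosanal 2. Wittig methylenation (Ph3PCH3Br, KOtBu, THF, 0 °C to rt) would give tricos-1-ene F2. Radical nitration with AgNO2 and TEMPO (4 Å molecular sieves, 1,2-dichloroethane, 70 °C) would convert the terminal alkene into (E)-1-nitrotricos-1-ene 7, here isolated. Compound 7 would enter step 4 with DBU cut to 1.2 equiv, so the route is rejoined at 7.

Step 3. Acetic acid may be eliminated during acetylation or work-up, followed by oligomerisation of the freed nitroalkene on storage; acid-induced retro-Henry cleavage is also possible. The fallback sets out from nitro alcohol 4. MsCl (1.1 equiv) and Et3N (2.5 equiv) in CH2Cl2 at −10 °C would form 1-nitrotricosan-2-yl methanesulfonate F3, which eliminates in the same flask to (E)-1-nitrotricos-1-ene 7. Compound 7 would be filtered quickly through silica and taken at once into step 4 (DBU 1.2 equiv), so the route is rejoined at 7.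

**Further compounds**
F1 | step 4 | tricos-1-yne | CCCCCCCCCCCCCCCCCCCCCC#C
F2 | step 2 | tricos-1-ene | CCCCCCCCCCCCCCCCCCCCCC=C
F3 | step 3 | 1-nitrotricosan-2-yl methanesulfonate (racemic) | CCCCCCCCCCCCCCCCCCCCCC(OS(C)(=O)=O)C[N+](=O)[O-]
A1 | direct plan | docosylmagnesium bromide | CCCCCCCCCCCCCCCCCCCCCC[Mg]Br
A2 | direct plan | dimethyl oxalate | COC(=O)C(=O)OC
A3 | direct plan | methyl 2-oxotetracosanoate | CCCCCCCCCCCCCCCCCCCCCCC(=O)C(=O)OC
A4 | direct plan | (E)-N,N-dimethyl-2-nitroethen-1-amine | CN(C)/C=C/[N+](=O)[O-]
A5 | direct plan | methyl 3-[(E)-2-nitroethenyl]-2-oxotetracosanoate (racemic) | CCCCCCCCCCCCCCCCCCCCCC(/C=C/[N+](=O)[O-])C(=O)C(=O)OC
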